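## Structural features

Pilosanol B is a catechin-type flavan-3-ol (ring A, the benzo ring with oxygens at C5 and C7; ring C, the dihydropyran; ring B, a catechol on C2) whose C8 is joined through one methylene carbon to a fully substituted acylphloroglucinol, ring D. The only stereocentres are the adjacent C2 (R, aryl-bearing) and C3 (S, hydroxyl-bearing) of ring C; they are trans and identical with those of (+)-catechin. Ring D is numbered here from the bridge-bearing carbon D1 and then carries OH at D2, isobutyryl at D3, OMe at D4, methyl at D5 and OH at D6. The fragile features are the seven free hydroxyl groups (air oxidation), the benzylic C2–O1 bond, which opens under base once the para-phenol of ring B is free (loss of the C2 configuration) and under strong acid, and ring A, which is nucleophilic at both C6 and C8. The real difficulty is ring D: it has no free position, and of its three oxygens only the one at D4, wedged between the C-methyl carbon and the acyl-bearing carbon, is an ether, which cannot be reached by ranking three phenols in an alkylation; the second difficulty is to attach the bridge at C8 and not at C6. The key step exploits that D3 and D4 are neighbouring carbons bearing an acyl group and an ether oxygen, the two carbons of a β-alkoxy ynone, whereas D2–D1–D6–D5 with its two oxygens, the bridge and the methyl group is the C1–C2–C3–C4 segment of a 2,4-disubstituted cyclohexane-1,3-dione, so that forming D2–D3 and D4–D5 by cycloaddition places all six substituents by their origin.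

## Logic of the disconnections

19 ⇒ 18. The five O–benzyl bonds (O3, O5, O7, O3', O4') are cut last. As ethers the hydroxyl groups survive strong base, an aryllithium and a thermal cycloaddition, and capping the ring B phenols blocks the base-induced opening of ring C. The forward step must remove five benzyl groups without touching the aryl ketone, the diarylmethane carbon or the C2–O1 bond, which calls for a neutral hydrogenolysis at low pressure.

18 ⇒ 17. The two aryl O–Si bonds at D2 and D6 are cut. This shows that both ring D phenols are former carbonyl oxygens. The forward step is a mild protonolysis that leaves the benzyl ethers and the flavan untouched.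

17 ⇒ 10 + 15 (through 16). The ring D bonds D2–D3 and D4–D5 are cut and a two-carbon saturated bridge is put back between D2 and D5. A hexasubstituted benzene becomes a cyclic bis(silyloxy)diene and a two-carbon alkyne, and no phenol has to be told from another because the ether oxygen arrives on the alkyne. The forward step demands one regiochemistry, a diene and dienophile that tolerate heat, and enough reactivity from a donor-substituted alkyne toward a fully substituted diene terminus.

15 ⇒ 14 ⇒ 11 + 12 (through 13). The ketone is traced back to the carbinol, and the bond between the alkyne carbon and the carbinol carbon is cut. This gives an alkoxyacetylide, available in the flask from 11, and the aldehyde 12. The forward steps must avoid acid and water, which would rearrange or hydrate the ynol ether.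

10 ⇒ 9. The two enol O–Si bonds are cut. The demand is on regiochemistry: the carbonyl next to the methyl-bearing carbon must enolise toward that carbon, so that the methyl group sits on the diene terminus and the unsubstituted CH2–CH2 becomes the bridge that is later expelled.

9 ⇒ 6 + 7 (through 8). The bond between the bridge carbon and D1 is cut; the bridge carbon becomes the aldehyde carbon on C8 and D1 the acidic C2 of the dione. This is the convergent point of the flavan and ring D halves. The forward step must alkylate carbon and not oxygen, and must reduce 8 before a second dione adds to it.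

6 ⇒ 4 (through 5) ⇒ 3. The C8–CHO bond and then the C8–Br bond are cut. The C6/C8 question is settled by an electrophilic bromination whose C8 preference on such ethers is established. The metalation must be faster than any attack on the benzyl ethers.

3 ⇒ 2 ⇒ 1. The benzyl ethers are cut in two stages, phenols under weak base and the C3 alcohol under strong base. This keeps strong base away from free phenols and so protects C2. Both stereocentres of 19 are bought with 1 and are never touched.

## Other disconnections considered

Alternative 1: The cut runs through ring C at O1–C2 and C3–C4, with a formyl carbon standing in for the C3 oxygen. In the forward step the ring A salicylaldehyde A1, which already carries the complete ring D on its C8 methylene, and the ring B cinnamaldehyde A2 would be joined under a diarylprolinol silyl ether. The sequence is iminium formation from A2, oxa-Michael addition of the phenol (O1–C2), and aldol condensation of the enamine with the aldehyde of A1 (C3–C4), giving the 2H-chromene-3-carbaldehyde A3.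
- In its favour: C2 is set by a catalyst, the reaction is mild and convergent, and no chiral-pool material is needed.
- Against it here: A1 contains ring D, so the methylation pattern, the hardest feature, is left to a separate and unsolved synthesis. The flavan is built although it can be bought as 1. After the key step the C3=C4 bond must be reduced, the formyl carbon exchanged for oxygen and the 2,3-trans relation secured, and C3 is then set by equilibration and not by the key step.
- Comparison: on mechanism this cascade has closer precedent for its exact pairing than the chosen cycloaddition, so on that point it is the better. On protecting groups the two are equal (benzyl ethers, one hydrogenolysis). On structure the chosen plan answers the ring D problem and takes both stereocentres from 1. On step economy the alternative is expected to be clearly longer.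

Alternative 2: Three ring D bonds are cut, D1–D2, D5–D6 and D2–D3, and the isobutyryl group is removed from D3. In the forward step 3-methoxy-2-methylcyclobutenone A4 and the triisopropylsilyloxy alkyne A5, mounted on the C8 methylene of penta-O-benzylcatechin, would be heated. The sequence is ring opening to a vinylketene, (2+2) addition to the alkyne, four-electron ring opening and six-electron electrocyclisation, giving the phenol A6 with OMe at D4, free OH at D2 and a silyl ether at D6.
- In its favour: the three oxygens leave the key step mutually distinguished by their origin, there is no enolisation regiochemistry to control, and the pairing of an alkoxy vinylketene with an electron-rich siloxyalkyne is the standard one for this benzannulation.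
- Against it here: A5 needs an ester-to-ynolate homologation on a C8 acetic ester and A4 its own preparation. Ring D emerges without the acyl group, which must then be placed at D3 by O-acylation and Fries shift or by Friedel–Crafts acylation, in the presence of the nucleophilic C6–H of ring A and of Lewis-acid-sensitive benzyl ethers. A separate desilylation follows.
- Comparison: on electronic matching and on certainty of the oxygen pattern this alternative is at least the equal and probably the better of the chosen plan, which pairs an electron-rich diene with a donor-deactivated dienophile. On chiral pool, C8 logic and the number of rings formed the two are equal. The chosen plan brings the acyl group in with the ring, needs no Lewis acid after the benzyl groups are on, and is expected to be about three steps shorter.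

Alternative 3: The cut is at O1–C8a of ring C and at the bond from C8 to the bridge carbon, which is carried as a carbinol. In the forward step the open-chain bromo-iodo alcohol A7 would be treated with iPrMgCl·LiCl. Alkoxide formation, iodine–magnesium exchange at C8 and loss of bromide would give the C8–C8a aryne; the C2 alkoxide would add at C8a to close ring C, and the C8 arylmagnesium so formed would add to the ring D aldehyde A8, giving the carbinol A9 as epimers.
- In its favour: two bonds in two different parts of the molecule are made in one flask, the C8 attachment is enforced by the aryne geometry and not by a selectivity, and the carbinol oxygen would leave in the final hydrogenolysis together with seven benzyl groups.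
- Against it here: A7 demands an enantioselective synthesis of the two stereocentres that 1 supplies. A8 is again ring D with the difficult methylation pattern. The ortho-bromo arylmagnesium eliminates only on warming, and a di-ortho-oxygenated arylmagnesium must then add to a di-ortho-substituted aldehyde lying next to a ketone.
- Comparison: on positional control at C8 and on the number of steps after the key step (one against two) this alternative is the better, and in convergence it is at least the equal. On structure it leaves the central ring D problem unsolved. On mechanism its cascade asks three organometallic events to run in a fixed order, where the chosen plan asks one pericyclic pair. The overall count is expected to be higher.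

Key step: step 9

Remark on the structures: the flavan descriptors of 19 are 2R,3S (trans), those of 1, and diene 10 and ynone 15 map onto ring D atom for atom with the required regiochemistry, so the precursor and product of the key step are used with their constitution unchanged. The points tightened are an iodide-free, equilibrating silylation in step 6 and the use of 10 and 15 without chromatography.

Remark on stereochemistry: 7 is racemic, and the methyl-bearing carbon of 8 and 9, the alkene geometry of 8, the carbinol carbon of 14 and the bridgeheads of 16 are left undefined because all of them become trigonal or are lost.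

## Route

Step 1
Reactants: 1 (+)-catechin
Product: 2 5,7,3',4'-tetra-O-benzylcatechin (free 3-OH; 2R,3S)
Conditions: BnBr (4.4 equiv), K2CO3 (4.4 equiv), DMF, 0 °C → rt
Reagents that add atoms: benzyl bromide, BrCc1ccccc1
Why: Williamson ether synthesis; carbonate deprotonates only the four phenols, so the C3 alcohol stays free, and capping the 4'-phenol early shuts down the quinone-methide pathway that would epimerise C2.

Step 2
Reactants: 2 5,7,3',4'-tetra-O-benzylcatechin
Product: 3 3,5,7,3',4'-penta-O-benzylcatechin (2R,3S)
Conditions: NaH, BnBr, DMF, 0 °C → rt
Reagents that add atoms: benzyl bromide, BrCc1ccccc1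
Why: Williamson ether synthesis of the secondary alkoxide formed with NaH; with all phenols capped there is no base-induced ring opening, so the trans C2/C3 relation is kept.

Step 3
Reactants: 3 3,5,7,3',4'-penta-O-benzylcatechin
Product: 4 8-bromo-penta-O-benzylcatechin
Conditions: NBS (1.0 equiv), CH2Cl2, −78 °C → rt
Reagents that add atoms: N-bromosuccinimide, O=C1CCC(=O)N1Br
Why: Electrophilic aromatic bromination of the phloroglucinol-type ring A; C8, flanked by the ring oxygen and one benzyloxy group, is less hindered than C6 between two benzyloxy groups, and C8 selectivity on 3-O-protected tetra-O-benzyl flavan-3-ols is established behaviour. One equivalent at low temperature avoids the 6,8-dibromide.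

Step 4
Reactants: 4 8-bromo-penta-O-benzylcatechin
Product: 6 8-formyl-penta-O-benzylcatechin, via 8-lithio-penta-O-benzylcatechin 5 (not isolated)
Conditions: n-BuLi, THF, −78 °C; DMF, −78 → 0 °C; H2O
Reagents that add atoms: N,N-dimethylformamide, CN(C)C=O
Why: Bromine–lithium exchange followed by formylation of the aryllithium with a formamide (Bouveault aldehyde synthesis); exchange at −78 °C is faster than deprotonation of the benzyl ethers, and the tetrahedral adduct releases the aldehyde only on aqueous quench, so no second addition occurs.

Step 5
Reactants: 6 8-formyl-penta-O-benzylcatechin; 7 4-methylcyclohexane-1,3-dione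
Product: 9 2-(penta-O-benzylcatechin-8-ylmethyl)-4-methylcyclohexane-1,3-dione (epimers and enol tautomers), via the 2-arylmethylidene-1,3-dione 8 (not isolated)
Conditions: diethyl 2,6-dimethyl-1,4-dihydropyridine-3,5-dicarboxylate (Hantzsch ester, 1.2 equiv), L-proline (20 mol %), CH2Cl2, rt
Reagents that add atoms: none
Why: Organocatalytic three-component reductive alkylation: proline-mediated Knoevenagel condensation at the acidic C2 of the dione gives 8, which is reduced at once by hydride transfer from the dihydropyridine, so that neither O-alkylation nor addition of a second dione to 8 intervenes. The methyl-bearing centre is left undefined because it becomes trigonal in step 6.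

Step 6
Reactants: 9 2-(penta-O-benzylcatechin-8-ylmethyl)-4-methylcyclohexane-1,3-dione
Product: 10 4-methyl-2-(penta-O-benzylcatechin-8-ylmethyl)-1,3-bis(trimethylsilyloxy)cyclohexa-1,3-diene
Conditions: TMSOTf (2.5 equiv), Et3N (3.5 equiv), CH2Cl2, 0 °C → rt; pentane extraction under argon, used crude
Reagents that add atoms: trimethylsilyl trifluoromethanesulfonate, C[Si](C)(C)OS(=O)(=O)C(F)(F)F
Why: Double O-silylation by soft enolisation: the 3-silyloxy enone formed first is silylated at its carbonyl to a 1,3-bis(silyloxy)allyl cation, and loss of the methine proton gives the tetrasubstituted, more stable enol ether, toward which the ammonium triflate present lets the isomers equilibrate. An iodide-based silylation is avoided because iodosilane formed in the flask would attack the benzyl ethers; any diene enolised toward the CH2 would later lose propene and give a des-methyl by-product.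

Step 7
Reactants: 11 chloroacetaldehyde dimethyl acetal; 12 isobutyraldehyde
Product: 14 1-methoxy-4-methylpent-1-yn-3-ol (racemic), via lithium methoxyacetylide 13 (not isolated)
Conditions: LiNEt2 (3.1 equiv, from Et2NH and n-BuLi), THF, 0 °C → rt; then 12, −78 → 0 °C; H2O
Reagents that add atoms: none
Why: Double elimination of the chloroacetal with three equivalents of lithium amide (loss of methanol, loss of HCl, deprotonation) gives the alkoxyacetylide 13, which adds to the aldehyde carbonyl (acetylide 1,2-addition). The carbinol centre is racemic and is destroyed in step 8; the work-up is kept neutral to basic because the ynol ether carbinol undergoes Meyer–Schuster rearrangement under acid.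

Step 8
Reactants: 14 1-methoxy-4-methylpent-1-yn-3-ol
Product: 15 1-methoxy-4-methylpent-1-yn-3-one
Conditions: activated MnO2 (15 equiv), CH2Cl2, rt; filtration through Celite, cold concentration, used at once
Reagents that add atoms: none
Why: Heterogeneous MnO2 oxidation of a propargylic alcohol; it is neutral, anhydrous and non-nucleophilic, so the acid- and water-sensitive ynol ether should survive, and filtration alone delivers the volatile ynone.

Step 9
Reactants: 10 4-methyl-2-(penta-O-benzylcatechin-8-ylmethyl)-1,3-bis(trimethylsilyloxy)cyclohexa-1,3-diene; 15 1-methoxy-4-methylpent-1-yn-3-one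
Product: 17 penta-O-benzyl pilosanol B bis(trimethylsilyl) ether, via bicyclo[2.2.2]octa-2,5-diene cycloadduct 16 (not isolated)
Conditions: 15 (3 equiv), o-xylene, sealed tube, 120 °C then 170 °C (−C2H4)
Reagents that add atoms: none
Why: The diene 10 has its HOMO raised by two silyloxy groups, with the largest coefficient at the methyl-bearing terminus D5, and the ynone 15 has its largest LUMO coefficient at the methoxy-bearing carbon β to the carbonyl; the two should combine in a concerted but asynchronous normal-demand (4+2) cycloaddition in which D4–D5 bonding runs ahead of D2–D3 bonding, giving 16. On further heating 16 should undergo a thermally allowed retro-(4+2) cycloreversion that expels the saturated two-carbon bridge as ethylene and leaves the benzene ring of 17, which makes the sequence irreversible (Alder–Rickert reaction). The closest known reaction type is the resorcinol synthesis from 1,3-bis(silyloxy)cyclohexa-1,3-dienes and acetylenic esters or ketones with loss of an alkene. Ring D is closed by intermolecular (4+2) annulation as a bridged six-membered ring, both bonds being made suprafacially on one diene face, and is unveiled by the cycloreversion. No stereocentre is created: the two bridgeheads of 16 form as a mixture relative to C2/C3 and vanish with the ethylene, while C2 and C3 are spectators. The step needs regioselectivity (acyl next to the silyloxy terminus D2, methoxy next to D5), which the matched polarisation of the partners secures, and chemoselectivity for cycloaddition over silyl transfer or conjugate addition, which neutral, aprotic, Lewis-acid-free heating favours. The dienophile is used in excess in a closed vessel because it is volatile and because its donor group and the fully substituted diene terminus slow the addition.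

Step 10
Reactants: 17 penta-O-benzyl pilosanol B bis(trimethylsilyl) ether
Product: 18 penta-O-benzyl pilosanol B (ring D diphenol)
Conditions: 0.5 M aq. HCl, THF, 0 °C → rt
Reagents that add atoms: none
Why: Acid-catalysed hydrolysis of aryl trimethylsilyl ethers, which are far more labile than benzyl ethers; the phenol next to the ketone is released into a strong intramolecular hydrogen bond, and the flavan ether and its stereocentres are not affected at this acidity.

Step 11
Reactants: 18 penta-O-benzyl pilosanol B
Product: 19 pilosanol B
Conditions: H2 (1 atm), Pd(OH)2 on carbon (20 wt %), THF–MeOH (1:1), rt; work-up under argon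
Reagents that add atoms: none
Why: Catalytic hydrogenolysis of five benzyl ethers; the acylphloroglucinol ketone is a chelated vinylogous acid and should resist reduction at one atmosphere, and the diarylmethane and the C2–O1 bond have no good leaving group under neutral conditions. No base is present, so C2 and C3 are not epimerised.

## Compound list

1 | (+)-catechin, (2R,3S)-2-(3,4-dihydroxyphenyl)chromane-3,5,7-triol | Oc1cc(O)c2c(c1)O[C@H](c1ccc(O)c(O)c1)[C@@H](O)C2 | starting material
2 | 5,7,3',4'-tetra-O-benzylcatechin | c1c(OCc2ccccc2)cc(OCc2ccccc2)c2c1O[C@H](c1ccc(OCc3ccccc3)c(OCc3ccccc3)c1)[C@@H](O)C2 | intermediate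
3 | 3,5,7,3',4'-penta-O-benzylcatechin | c1c(OCc2ccccc2)cc(OCc2ccccc2)c2c1O[C@H](c1ccc(OCc3ccccc3)c(OCc3ccccc3)c1)[C@@H](OCc1ccccc1)C2 | intermediate
4 | 8-bromo-penta-O-benzylcatechin | Brc1c(OCc2ccccc2)cc(OCc2ccccc2)c2c1O[C@H](c1ccc(OCc3ccccc3)c(OCc3ccccc3)c1)[C@@H](OCc1ccccc1)C2 | intermediate
5 | 8-lithio-penta-O-benzylcatechin | [Li]c1c(OCc2ccccc2)cc(OCc2ccccc2)c2c1O[C@H](c1ccc(OCc3ccccc3)c(OCc3ccccc3)c1)[C@@H](OCc1ccccc1)C2 | intermediate
6 | 8-formyl-penta-O-benzylcatechin | O=Cc1c(OCc2ccccc2)cc(OCc2ccccc2)c2c1O[C@H](c1ccc(OCc3ccccc3)c(OCc3ccccc3)c1)[C@@H](OCc1ccccc1)C2 | intermediate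
7 | 4-methylcyclohexane-1,3-dione (racemic) | CC1CCC(=O)CC1=O | starting material
8 | 2-(penta-O-benzylcatechin-8-ylmethylidene)-4-methylcyclohexane-1,3-dione | CC1CCC(=O)C(=Cc2c(OCc3ccccc3)cc(OCc3ccccc3)c3c2O[C@H](c2ccc(OCc4ccccc4)c(OCc4ccccc4)c2)[C@@H](OCc2ccccc2)C3)C1=O | intermediate
9 | 2-(penta-O-benzylcatechin-8-ylmethyl)-4-methylcyclohexane-1,3-dione | CC1CCC(=O)C(Cc2c(OCc3ccccc3)cc(OCc3ccccc3)c3c2O[C@H](c2ccc(OCc4ccccc4)c(OCc4ccccc4)c2)[C@@H](OCc2ccccc2)C3)C1=O | intermediate
10 | 4-methyl-2-(penta-O-benzylcatechin-8-ylmethyl)-1,3-bis(trimethylsilyloxy)cyclohexa-1,3-diene | C[Si](C)(C)OC1=C(Cc2c(OCc3ccccc3)cc(OCc3ccccc3)c3c2O[C@H](c2ccc(OCc4ccccc4)c(OCc4ccccc4)c2)[C@@H](OCc2ccccc2)C3)C(O[Si](C)(C)C)=C(C)CC1 | intermediate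
11 | chloroacetaldehyde dimethyl acetal | COC(CCl)OC | starting material
12 | isobutyraldehyde | CC(C)C=O | starting material
13 | lithium methoxyacetylide | [Li]C#COC | intermediate
14 | 1-methoxy-4-methylpent-1-yn-3-ol (racemic) | COC#CC(O)C(C)C | intermediate
15 | 1-methoxy-4-methylpent-1-yn-3-one | COC#CC(=O)C(C)C | intermediate
16 | bicyclo[2.2.2]octa-2,5-diene cycloadduct: bridgeheads bear OSiMe3 and CH3; one alkene bears the catechin-8-ylmethyl group and OSiMe3, the other OMe and isobutyryl; bridgehead epimers | C[Si](C)(C)OC12CCC(C)(C(OC)=C1C(=O)C(C)C)C(O[Si](C)(C)C)=C2Cc1c(OCc2ccccc2)cc(OCc2ccccc2)c2c1O[C@H](c1ccc(OCc3ccccc3)c(OCc3ccccc3)c1)[C@@H](OCc1ccccc1)C2 | intermediate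
17 | penta-O-benzyl pilosanol B bis(trimethylsilyl) ether | COc1c(C)c(O[Si](C)(C)C)c(Cc2c(OCc3ccccc3)cc(OCc3ccccc3)c3c2O[C@H](c2ccc(OCc4ccccc4)c(OCc4ccccc4)c2)[C@@H](OCc2ccccc2)C3)c(O[Si](C)(C)C)c1C(=O)C(C)C | intermediate
18 | penta-O-benzyl pilosanol B | COc1c(C)c(O)c(Cc2c(OCc3ccccc3)cc(OCc3ccccc3)c3c2O[C@H](c2ccc(OCc4ccccc4)c(OCc4ccccc4)c2)[C@@H](OCc2ccccc2)C3)c(O)c1C(=O)C(C)C | intermediate
19 | pilosanol B | COc1c(C)c(O)c(Cc2c(O)cc(O)c3c2O[C@H](c2ccc(O)c(O)c2)[C@@H](O)C3)c(O)c1C(=O)C(C)C | target

## Step count and least certain steps

Total step count: 11. Longest linear sequence: 9 steps (steps 1–6 and 9–11, from 1 to 19); steps 7 and 8 are the two-step branch to 15.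

**Step 9 (key step).** The cycloaddition may be too slow, because the methoxy group raises the LUMO of the dienophile and the attacking diene terminus is fully substituted. Competing processes would then be protodesilylation of the diene back toward 9, stepwise conjugate addition at the methoxy-bearing carbon with loss of methoxide, and thermal oligomerisation of the ynone.

The fallback replaces the donor-substituted dienophile by an acceptor-only halo-ynone and brings in the methoxy group afterwards. It sets out from 10 and returns at 18.
- Purchased 4-methylpent-1-yn-3-ol F1 would be brominated at the alkyne terminus (NBS, catalytic AgNO3, acetone) to 1-bromo-4-methylpent-1-yn-3-ol F2, and this oxidised with MnO2 to 1-bromo-4-methylpent-1-yn-3-one F3.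
- Heating 10 with F3 should give, by the same regiochemistry (the bromine-bearing carbon is the β-carbon), the bicyclic cycloadduct F4 and, after loss of ethylene, the ring D bromide bis(trimethylsilyl) ether F5.
- Dilute HCl would give the bromo diphenol F6.
- A copper-catalysed Ullmann-type methoxylation (NaOMe, CuBr, MeOH–DMF, 110 °C), helped by the ortho acyl group, would convert F6 into 18.

**Step 6.** Enolisation may go toward the unsubstituted CH2 instead of the methyl-bearing carbon, and the diene may be partly hydrolysed during handling. The wrong regiochemistry would pass through the key step with loss of propene and erode the yield of 17.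

The fallback fixes the regiochemistry by a kinetic deprotonation that has only one site. It sets out from 9 and returns at 19.
- Mitsunobu O-benzylation of 9 (BnOH, PPh3, DIAD, THF) should favour the oxygen remote from the methyl group and give 3-benzyloxy-6-methyl-2-(penta-O-benzylcatechin-8-ylmethyl)cyclohex-2-enone F7, separated from its regioisomer.
- In F7 the only α' position is the methyl-bearing methine, so LiN(iPr)2 at −78 °C followed by TMSCl should give the 1-benzyloxy-3-trimethylsilyloxy diene F8.
- Heating F8 with 15 should give the cycloadduct F9 and then hexa-O-benzyl pilosanol B mono(trimethylsilyl) ether F10.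
- Dilute HCl would give hexa-O-benzyl pilosanol B F11, and the hydrogenolysis of step 11 applied to F11 would give 19.

**Step 5.** The Knoevenagel condensation may stall, since the aldehyde is flanked by two oxygen substituents and deactivated by three donors. The dihydropyridine would then be consumed unproductively or the dione would self-condense.

The fallback replaces condensation and reduction by a cationic alkylation. It sets out from 6 and returns at 9. NaBH4 would reduce 6 to 8-hydroxymethyl-penta-O-benzylcatechin F12, whose trioxygenated benzylic position ionises readily. Catalytic TsOH with an excess of 7 in CH2Cl2–MeNO2 should then give 9 by dehydrative C-benzylation of the dione (a Friedel–Crafts-type alkylation of the enol), the excess of 7 suppressing attack of the cation on C6 of a second flavan.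

**Step 8.** The ynol ether carbinol or the ynone may rearrange or hydrate on the oxide surface, and the volatile product may be lost on concentration.

The fallback avoids the oxidation. It sets out from 11 and returns at 15. The acetylide 13, generated as in step 7, would be acylated at −78 °C with purchased N-methoxy-N-methylisobutyramide F13; the chelated tetrahedral adduct collapses only on a buffered quench and should give 15 directly.

## Further compounds

F1 | step 9 | 4-methylpent-1-yn-3-ol (purchased) | C#CC(O)C(C)C
F2 | step 9 | 1-bromo-4-methylpent-1-yn-3-ol | BrC#CC(O)C(C)C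
F3 | step 9 | 1-bromo-4-methylpent-1-yn-3-one | BrC#CC(=O)C(C)C
F4 | step 9 | bromo bicyclo[2.2.2]octa-2,5-diene cycloadduct of 10 and F3 | C[Si](C)(C)OC12CCC(C)(C(Br)=C1C(=O)C(C)C)C(O[Si](C)(C)C)=C2Cc1c(OCc2ccccc2)cc(OCc2ccccc2)c2c1O[C@H](c1ccc(OCc3ccccc3)c(OCc3ccccc3)c1)[C@@H](OCc1ccccc1)C2
F5 | step 9 | ring D bromide bis(trimethylsilyl) ether (Br in place of OMe of 17) | CC(C)C(=O)c1c(Br)c(C)c(O[Si](C)(C)C)c(Cc2c(OCc3ccccc3)cc(OCc3ccccc3)c3c2O[C@H](c2ccc(OCc4ccccc4)c(OCc4ccccc4)c2)[C@@H](OCc2ccccc2)C3)c1O[Si](C)(C)C
F6 | step 9 | ring D bromide diphenol (Br in place of OMe of 18) | CC(C)C(=O)c1c(Br)c(C)c(O)c(Cc2c(OCc3ccccc3)cc(OCc3ccccc3)c3c2O[C@H](c2ccc(OCc4ccccc4)c(OCc4ccccc4)c2)[C@@H](OCc2ccccc2)C3)c1O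
F7 | step 6 | 3-benzyloxy-6-methyl-2-(penta-O-benzylcatechin-8-ylmethyl)cyclohex-2-enone | CC1CCC(OCc2ccccc2)=C(Cc2c(OCc3ccccc3)cc(OCc3ccccc3)c3c2O[C@H](c2ccc(OCc4ccccc4)c(OCc4ccccc4)c2)[C@@H](OCc2ccccc2)C3)C1=O
F8 | step 6 | 1-benzyloxy-4-methyl-2-(penta-O-benzylcatechin-8-ylmethyl)-3-(trimethylsilyloxy)cyclohexa-1,3-diene | CC1=C(O[Si](C)(C)C)C(Cc2c(OCc3ccccc3)cc(OCc3ccccc3)c3c2O[C@H](c2ccc(OCc4ccccc4)c(OCc4ccccc4)c2)[C@@H](OCc2ccccc2)C3)=C(OCc2ccccc2)CC1
F9 | step 6 | bicyclo[2.2.2]octa-2,5-diene cycloadduct of F8 and 15 | C(c1ccccc1)OC12CCC(C)(C(OC)=C1C(=O)C(C)C)C(O[Si](C)(C)C)=C2Cc1c(OCc2ccccc2)cc(OCc2ccccc2)c2c1O[C@H](c1ccc(OCc3ccccc3)c(OCc3ccccc3)c1)[C@@H](OCc1ccccc1)C2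
F10 | step 6 | hexa-O-benzyl pilosanol B mono(trimethylsilyl) ether | COc1c(C)c(O[Si](C)(C)C)c(Cc2c(OCc3ccccc3)cc(OCc3ccccc3)c3c2O[C@H](c2ccc(OCc4ccccc4)c(OCc4ccccc4)c2)[C@@H](OCc2ccccc2)C3)c(OCc2ccccc2)c1C(=O)C(C)C
F11 | step 6 | hexa-O-benzyl pilosanol B (free phenol between bridge and methyl) | COc1c(C)c(O)c(Cc2c(OCc3ccccc3)cc(OCc3ccccc3)c3c2O[C@H](c2ccc(OCc4ccccc4)c(OCc4ccccc4)c2)[C@@H](OCc2ccccc2)C3)c(OCc2ccccc2)c1C(=O)C(C)C
F12 | step 5 | 8-hydroxymethyl-penta-O-benzylcatechin | OCc1c(OCc2ccccc2)cc(OCc2ccccc2)c2c1O[C@H](c1ccc(OCc3ccccc3)c(OCc3ccccc3)c1)[C@@H](OCc1ccccc1)C2
F13 | step 8 | N-methoxy-N-methylisobutyramide (purchased) | CON(C)C(=O)C(C)C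
A1 | alternative 1 | ring A salicylaldehyde carrying the ring D benzyl group at C8 | COc1c(C)c(OCc2ccccc2)c(Cc2c(OCc3ccccc3)cc(OCc3ccccc3)c(C=O)c2O)c(OCc2ccccc2)c1C(=O)C(C)C
A2 | alternative 1 | (E)-3,4-bis(benzyloxy)cinnamaldehyde | O=C/C=C/c1ccc(OCc2ccccc2)c(OCc2ccccc2)c1
A3 | alternative 1 | 2-aryl-2H-chromene-3-carbaldehyde with the ring D benzyl group at C8 | COc1c(C)c(OCc2ccccc2)c(Cc2c(OCc3ccccc3)cc(OCc3ccccc3)c3c2O[C@H](c2ccc(OCc4ccccc4)c(OCc4ccccc4)c2)C(C=O)=C3)c(OCc2ccccc2)c1C(=O)C(C)C
A4 | alternative 2 | 3-methoxy-2-methylcyclobut-2-en-1-one | COC1=C(C)C(=O)C1
A5 | alternative 2 | triisopropylsilyl ynol ether of 3-(penta-O-benzylcatechin-8-yl)prop-1-yne | CC(C)[Si](OC#CCc1c(OCc2ccccc2)cc(OCc2ccccc2)c2c1O[C@H](c1ccc(OCc3ccccc3)c(OCc3ccccc3)c1)[C@@H](OCc1ccccc1)C2)(C(C)C)C(C)C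
A6 | alternative 2 | ring D phenol without the isobutyryl group (OMe, free OH, triisopropylsilyloxy) on penta-O-benzylcatechin | COc1cc(O)c(Cc2c(OCc3ccccc3)cc(OCc3ccccc3)c3c2O[C@H](c2ccc(OCc4ccccc4)c(OCc4ccccc4)c2)[C@@H](OCc2ccccc2)C3)c(O[Si](C(C)C)(C(C)C)C(C)C)c1C
A7 | alternative 3 | open-chain 1-aryl-2-benzyloxy-3-(2-bromo-3-iodo-4,6-bis(benzyloxy)phenyl)propan-1-ol | O[C@H](c1ccc(OCc2ccccc2)c(OCc2ccccc2)c1)[C@@H](OCc1ccccc1)Cc1c(Br)c(I)c(OCc2ccccc2)cc1OCc1ccccc1
A8 | alternative 3 | 2,6-bis(benzyloxy)-3-isobutyryl-4-methoxy-5-methylbenzaldehyde | COc1c(C)c(OCc2ccccc2)c(C=O)c(OCc2ccccc2)c1C(=O)C(C)C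
A9 | alternative 3 | hepta-O-benzyl pilosanol B with hydroxyl on the bridge carbon (carbinol epimers) | COc1c(C)c(OCc2ccccc2)c(C(O)c2c(OCc3ccccc3)cc(OCc3ccccc3)c3c2O[C@H](c2ccc(OCc4ccccc4)c(OCc4ccccc4)c2)[C@@H](OCc2ccccc2)C3)c(OCc2ccccc2)c1C(=O)C(C)C
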